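**Retrosynthetic overview**

1. Numbering: C1 is the fully substituted carbinol carrying the C7 CH2O arm, then C2 (OBz), C3=C4, C5 (OBz), C6 (OH); all four ring oxygens lie on one face. The plan rests on the cis-ene-1,4-diol C2(O)–C3=C4–C5(O) that brackets the cis C1/C6 diol of the cyclohexene ring.
2. Cutting C2–C3 and C4–C5 gives (Z)-1,2-diiodoethene (C3=C4) and the cis-diformyl dioxolane 11 (C2, C1, C6, C5, with C7 on C1). One nickel/chromium-mediated operation joins them and closes the only carbocycle.
3. Dialdehyde 11 comes from diol 10 and the branched lactol 7, made by formaldehyde aldol on 2,3-O-isopropylidene-L-erythrose from L-arabinose. C4 of arabinose becomes C6; the aldol sets C1.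
4. O7 is carried as a silyl ether, because an ester could shift between the two CH2O arms of C1 in diol 10 and erase that stereocentre. After ring formation: desilylation, tribenzoylation, acetonide hydrolysis.

Key step: step 7

Assumption: (Z)-1,2-diiodoethene is taken as a purchasable reagent, used freshly filtered through basic alumina and in the dark, because iodine traces or light convert it into the E isomer, which cannot close the ring.

**Route**

Step 1
Reactants: 1 L-arabinose; 2 2,2-dimethoxypropane
Product: 3 3,4-O-isopropylidene-L-arabinopyranose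
Conditions: TsOH·H2O (cat.), DMF, rt; Et3N quench
Reagents that add atoms: 2,2-dimethoxypropane, COC(C)(C)OC
Why: Acid-catalysed transacetalisation under kinetic control should take the only cis-vicinal diol of the pyranose (O3/O4), a standard acetonation that forms no stereocentre and leaves the C1/C2 glycol free for cleavage.

Step 2
Reactants: 3 3,4-O-isopropylidene-L-arabinopyranose
Product: 5 2,3-O-isopropylidene-L-erythrofuranose, via 4-O-formyl-2,3-O-isopropylidene-L-erythrose 4 (not isolated)
Conditions: NaIO4 (1.2 equiv), H2O, 0 °C → rt; then Na2CO3, rt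
Reagents that add atoms: none
Why: Periodate glycol cleavage (Malaprade reaction) of the C1–C2 bond excises the anomeric carbon as a formate ester, which carbonate hydrolyses so that the hydroxy aldehyde closes to the lactol; the two remaining stereocentres are not touched.

Step 3
Reactants: 5 2,3-O-isopropylidene-L-erythrofuranose; 6 formaldehyde
Product: 7 2-C-(hydroxymethyl)-2,3-O-isopropylidene-L-erythrofuranose
Conditions: 37% aq. HCHO (excess), K2CO3, MeOH, 65 °C
Reagents that add atoms: formaldehyde, C=O
Why: Crossed aldol (hydroxymethylation) of the enolate of the open-chain aldehyde, a known reaction of 2,3-O-isopropylidene furanoses; the quaternary carbon (C1 of the target) is set by C3 of the sugar (C6 of the target), because formaldehyde enters trans to the C4 arm on the dioxolane and only that epimer can reclose to the cis-fused lactol, the reversible aldol funnelling material to it.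

Step 4
Reactants: 7 2-C-(hydroxymethyl)-2,3-O-isopropylidene-L-erythrofuranose; 8 tert-butyl(chloro)diphenylsilane
Product: 9 2-C-[(tert-butyldiphenylsilyloxy)methyl]-2,3-O-isopropylidene-L-erythrofuranose
Conditions: TBDPSCl (1.1 equiv), imidazole, DMF, 0 °C → rt
Reagents that add atoms: tert-butyl(chloro)diphenylsilane, CC(C)(C)[Si](Cl)(c1ccccc1)c1ccccc1
Why: Silylation with a bulky chlorosilane should take the primary hydroxyl in preference to the hindered hemiacetal hydroxyl, as in the 5-O-silylation of isopropylidene ribofuranose.

Step 5
Reactants: 9 2-C-[(tert-butyldiphenylsilyloxy)methyl]-2,3-O-isopropylidene-L-erythrofuranose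
Product: 10 [(4S,5S)-4-[(tert-butyldiphenylsilyloxy)methyl]-2,2-dimethyl-1,3-dioxolane-4,5-diyl]dimethanol (the two CH2OH groups cis)
Conditions: NaBH4, MeOH, 0 °C
Reagents that add atoms: none
Why: Borohydride reduction of the aldehyde in equilibrium with the lactol gives the 1,4-diol; silyl ether, acetonide and both stereocentres are inert.

Step 6
Reactants: 10 the cis-diol
Product: 11 (4S,5R)-4-[(tert-butyldiphenylsilyloxy)methyl]-2,2-dimethyl-1,3-dioxolane-4,5-dicarbaldehyde (formyl groups cis)
Conditions: (COCl)2, DMSO, CH2Cl2, −78 °C; then Et3N, −78 → −30 °C; short silica pad, used at once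
Reagents that add atoms: none
Why: Swern oxidation converts both hydroxyls into alkoxysulfonium salts before base is added, so no hydroxy aldehyde can lactolise and over-oxidise, and the low temperature limits epimerisation at the CH carbon next to the formyl group.

Step 7
Reactants: 11 the cis-dialdehyde; 12 (Z)-1,2-diiodoethene
Product: 14 (3aR,4R,7S,7aS)-3a-[(tert-butyldiphenylsilyloxy)methyl]-2,2-dimethyl-3a,4,7,7a-tetrahydro-1,3-benzodioxole-4,7-diol, via (Z)-iodovinyl carbinol mono-adduct 13 (not isolated)
Conditions: CrCl2 (8 equiv), NiCl2 (2 mol %), degassed DMF, rt, 11 and 12 (1.1 equiv) added over 10 h, final 0.01 M; aq. NH4Cl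
Reagents that add atoms: (Z)-1,2-diiodoethene, I/C=C\I
Why: Proposed new method: zerovalent nickel, formed from NiCl2 by CrCl2, inserts into one C–I bond of 12 and transmetalation gives a (Z)-2-iodovinyl species of trivalent chromium that adds to the less hindered formyl group (on the CH carbon, C5) to give 13 as its chromium alkoxide, after which the same sequence at the remaining C–I bond gives an alkenylchromium that adds to the C2 formyl group in a 6-exo-trig closure of the cyclohexene, the Z geometry surviving as C3=C4. The closest known reactions are the intermolecular Nozaki–Hiyama–Kishi coupling of Z-iodoalkenes with α-alkoxy aldehydes and the intramolecular Nozaki–Hiyama–Kishi ring closure; what is new is a vicinal diiodoalkene serving as a twofold donor in one pot. C5 is set in the intermolecular addition by C6 under polar Felkin–Anh control (dioxolane C–O bond anti to the incoming alkenyl group, attack past H6), the usual sense for alkenylchromium additions to α-alkoxy aldehydes, which gives the 5,6-cis carbinol. C2 is set in the ring closure by C1: with chromium bridging the formyl oxygen and O1, the nucleophile is tethered through C6 and can reach only the face that places the new hydroxyl cis to O1. The step needs carbonyl addition to outrun β-elimination of iodide from the cis-2-iodovinyl metal intermediates and ring closure to outrun oligomerisation; the cis placement of the two formyl groups on the dioxolane, the excess of CrCl2, the low nickel loading and slow addition at high dilution are meant to secure both.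

Step 8
Reactants: 14 the bicyclic silyl ether diol
Product: 15 (3aR,4R,7S,7aS)-3a-(hydroxymethyl)-2,2-dimethyl-3a,4,7,7a-tetrahydro-1,3-benzodioxole-4,7-diol
Conditions: TBAF, THF, 0 °C → rt
Reagents that add atoms: none
Why: Fluoride-induced cleavage of the silyl ether; no ester is present yet, so nothing can migrate under the basic fluoride.

Step 9
Reactants: 15 the triol; 16 benzoyl chloride
Product: 17 [(3aR,4R,7S,7aS)-4,7-bis(benzoyloxy)-2,2-dimethyl-3a,4,7,7a-tetrahydro-1,3-benzodioxol-3a-yl]methyl benzoate
Conditions: BzCl (4.5 equiv), pyridine, DMAP (0.2 equiv), CH2Cl2, 0 °C → rt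
Reagents that add atoms: benzoyl chloride, O=C(Cl)c1ccccc1
Why: DMAP-catalysed acylation should esterify the three free hydroxyls (primary O7, allylic O2 and O5) while O1 and O6 stay masked in the acetonide.

Step 10
Reactants: 17 the tribenzoate acetonide
Product: 18 [(1S,2R,5S,6S)-2,5-bis(benzoyloxy)-1,6-dihydroxycyclohex-3-en-1-yl]methyl benzoate (target)
Conditions: TFA–H2O (9:1), 0 °C, short reaction time
Reagents that add atoms: none
Why: Acid hydrolysis of the isopropylidene acetal frees the cis C1/C6 diol; benzoates and the alkene tolerate cold aqueous acid, and a short exposure limits benzoyl shift from O5 to O6.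

**Compound list**

1 | L-arabinose (pyranose form, anomeric centre open) | OC1OC[C@H](O)[C@H](O)[C@H]1O | starting material
2 | 2,2-dimethoxypropane | COC(C)(C)OC | starting material
3 | 3,4-O-isopropylidene-L-arabinopyranose | OC1OC[C@@H]2OC(C)(C)O[C@@H]2[C@H]1O | intermediate
4 | 4-O-formyl-2,3-O-isopropylidene-L-erythrose | O=COC[C@@H]1OC(C)(C)O[C@@H]1C=O | intermediate (not isolated)
5 | 2,3-O-isopropylidene-L-erythrofuranose (lactol, anomers) | OC1OC[C@@H]2OC(C)(C)O[C@H]12 | intermediate
6 | formaldehyde | C=O | starting material
7 | 2-C-(hydroxymethyl)-2,3-O-isopropylidene-L-erythrofuranose (CH2OH trans to the dioxolane oxygens) | OC1OC[C@@H]2OC(C)(C)O[C@]12CO | intermediate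
8 | tert-butyl(chloro)diphenylsilane | CC(C)(C)[Si](Cl)(c1ccccc1)c1ccccc1 | starting material
9 | 2-C-[(tert-butyldiphenylsilyloxy)methyl]-2,3-O-isopropylidene-L-erythrofuranose | OC1OC[C@@H]2OC(C)(C)O[C@]12CO[Si](c1ccccc1)(c1ccccc1)C(C)(C)C | intermediate
10 | [(4S,5S)-4-[(tert-butyldiphenylsilyloxy)methyl]-2,2-dimethyl-1,3-dioxolane-4,5-diyl]dimethanol | CC(C)(C)[Si](OC[C@]1(CO)OC(C)(C)O[C@H]1CO)(c1ccccc1)c1ccccc1 | intermediate
11 | (4S,5R)-4-[(tert-butyldiphenylsilyloxy)methyl]-2,2-dimethyl-1,3-dioxolane-4,5-dicarbaldehyde | CC(C)(C)[Si](OC[C@]1(C=O)OC(C)(C)O[C@H]1C=O)(c1ccccc1)c1ccccc1 | intermediate (key-step precursor)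
12 | (Z)-1,2-diiodoethene | I/C=C\I | starting material
13 | mono-adduct at the CH-bound formyl group: (Z)-3-iodoallylic alcohol still carrying the C2 formyl group (present as its chromium alkoxide, drawn as the alcohol) | CC(C)(C)[Si](OC[C@]1(C=O)OC(C)(C)O[C@H]1[C@@H](O)/C=C\I)(c1ccccc1)c1ccccc1 | intermediate (not isolated)
14 | (3aR,4R,7S,7aS)-3a-[(tert-butyldiphenylsilyloxy)methyl]-2,2-dimethyl-3a,4,7,7a-tetrahydro-1,3-benzodioxole-4,7-diol (cis-fused, both hydroxyls cis to the dioxolane oxygens) | CC(C)(C)[Si](OC[C@@]1(OC(C)(C)O2)[C@H](O)C=C[C@H](O)[C@@H]12)(c1ccccc1)c1ccccc1 | intermediate (key-step product)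
15 | (3aR,4R,7S,7aS)-3a-(hydroxymethyl)-2,2-dimethyl-3a,4,7,7a-tetrahydro-1,3-benzodioxole-4,7-diol | OC[C@@]1(OC(C)(C)O2)[C@H](O)C=C[C@H](O)[C@@H]12 | intermediate
16 | benzoyl chloride | O=C(Cl)c1ccccc1 | starting material
17 | [(3aR,4R,7S,7aS)-4,7-bis(benzoyloxy)-2,2-dimethyl-3a,4,7,7a-tetrahydro-1,3-benzodioxol-3a-yl]methyl benzoate | O=C(OC[C@@]1(OC(C)(C)O2)[C@H](OC(=O)c3ccccc3)C=C[C@H](OC(=O)c3ccccc3)[C@@H]12)c1ccccc1 | intermediate
18 | [(1S,2R,5S,6S)-2,5-bis(benzoyloxy)-1,6-dihydroxycyclohex-3-en-1-yl]methyl benzoate | O=C(OC[C@@]1(O)[C@H](OC(=O)c2ccccc2)C=C[C@H](OC(=O)c2ccccc2)[C@@H]1O)c1ccccc1 | target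

**Step count and risks**

Total steps: 10. Longest linear sequence: 10 (L-arabinose to target).

Step 7 (Proposed new method). What may go wrong:
- β-elimination of iodide from the cis-2-iodovinyl nickel or chromium intermediate, losing the two-carbon unit as acetylene before any carbonyl addition;
- capture of the second formyl group as a cyclic chromium lactolate by the alkoxide of the first addition, stalling ring closure;
- oligomerisation;
- poor facial selectivity in the ring-closing addition at C2, whose neighbour C1 is fully substituted.

Fallback with known chemistry, setting out from 11 and returning at 14: CH2=CHMgBr (5 equiv, THF, −78 → 0 °C) should add to both formyl groups, the magnesium lactolate formed after the first addition reopening under excess reagent, to give the divinyl diol F1. Ring-closing metathesis with the second-generation Grubbs catalyst (CH2Cl2, 40 °C) then forms C3=C4 and gives 14, which is separated from carbinol epimers by chromatography.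

Step 6. What may go wrong:
- incomplete double oxidation, with lactol formation and over-oxidation to a lactone;
- epimerisation at the CH carbon next to the formyl group by the amine base;
- hydration or self-condensation of the dialdehyde on work-up.

Fallback, setting out from 9 and returning at 11: Wittig methylenation of the lactol (Ph3P=CH2 from Ph3PCH3Br and KOtBu, THF, 0 °C → rt) masks the formyl group on the quaternary carbon as a vinyl group and leaves a single primary alcohol, the vinyl alcohol F2. Dess–Martin periodinane (NaHCO3, CH2Cl2) gives the vinyl aldehyde F3. Ozonolysis (O3, CH2Cl2, −78 °C; then Me2S) unveils the second formyl group without base and gives 11.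

Step 4. What may go wrong:
- competition of the hemiacetal hydroxyl with the neopentyl primary hydroxyl for the silyl chloride, giving anomeric or double silylation;
- sluggish reaction at the hindered primary position.

Fallback, setting out from 7 and returning at 9: exhaustive silylation (TBDPSCl 2.5 equiv, imidazole, DMF, 40 °C) gives the bis-silyl compound F4. The anomeric O–Si bond alone is then cleaved, since it is an acetal-type silyl ether with the far better leaving group (TBAF 1 equiv buffered with AcOH, THF, −20 °C), to give 9.

**Further compounds**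

F1 | step 7 | divinyl diol: 4,5-bis(1-hydroxyprop-2-enyl) dioxolane with both carbinols configured as C2 and C5 of 14 | CC(C)(C)[Si](OC[C@]1([C@H](O)C=C)OC(C)(C)O[C@H]1[C@@H](O)C=C)(c1ccccc1)c1ccccc1
F2 | step 6 | vinyl alcohol: 4-vinyl-5-(hydroxymethyl) dioxolane silyl ether | CC(C)(C)[Si](OC[C@]1(C=C)OC(C)(C)O[C@H]1CO)(c1ccccc1)c1ccccc1
F3 | step 6 | vinyl aldehyde: 4-vinyl-5-formyl dioxolane silyl ether | CC(C)(C)[Si](OC[C@]1(C=C)OC(C)(C)O[C@H]1C=O)(c1ccccc1)c1ccccc1
F4 | step 4 | bis-silyl compound: 1-O-silyl-2-C-(silyloxymethyl)-2,3-O-isopropylidene-L-erythrofuranose | CC(C)(C)[Si](OC1OC[C@@H]2OC(C)(C)O[C@]12CO[Si](c1ccccc1)(c1ccccc1)C(C)(C)C)(c1ccccc1)c1ccccc1
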